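A clean single step from electrophile to target cannot describe these runs: at 25.0 h in Tuesday's run, 8% is electrophile and 8% target, so 84.0% of the charge is neither. The electrophile's own decay can still be read.

| flask | electrophile | nucleophile | free base | remark | time |
|---|---|---|---|---|---|
| Friday's | 5 mM | 20 mM | 30 mM | run made earlier |  |
| Tuesday's | 20 mM | 20 mM | 30 mM | run made earlier |  |
| flask | 10 mM | 20.0 mM | 30.0 mM |  | 20 h |

| run | time / h | electrophile / % | target / % |
|---|---|---|---|
| Friday's | 2.00 | 77 | 12 |
| Friday's | 6.00 | 42 | 24 |
| Friday's | 12.0 | 23 | 34 |
| Friday's | 15.0 | 18 | 33 |
| Friday's | 25.0 | 5 | 37 |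
| Tuesday's | 2.00 | 71 | 8 |
| Tuesday's | 4.00 | 49 | 13 |
| Tuesday's | 6.00 | 33 | 9 |
| Tuesday's | 12.0 | 18 | 12 |
| Tuesday's | 25.0 | 8 | 8 |

(scatter of a reading: 1.5 percentage points)

- the numbers in the tables scatter with a standard deviation of 1.5 percentage points
- what has gone from electrophile into another species counts as reacted, even if it can come back
- the earlier runs do not show how much of nucleophile is bound; that part of a forecast is a guess

- part of the electrophile that has reacted at 20 h
- share of the unused nucleophile that is free and not bound as protonated nucleophile, at 20 h

I carry one quantity, the decay constant: the logarithm of charged over left, divided by time, an apparent first-order constant averaged over the run. The two extreme versions of this flask are Friday's dilute run and Tuesday's crowded one, and I read each at its last reading: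

Friday's: 0.120 /h, so I reckon 90.9% reacted at 20 h

Tuesday's: 0.101 /h, so I reckon 86.7% reacted at 20 h

The flask holds 10 mM of electrophile, between 5 mM and 20 mM, with nucleophile and free base as in both runs, so I place it between them:

midway: 0.110 /h, so I reckon 88.9% reacted at 20 h

The forecast says 90% (86% to 94%), above my figure, on the ground that “A 10 mM run should fall between these”. The runs do not show how much nucleophile is bound, so I take the forecast's 80% free (55% to 97%) as a guess.

The flask gives 90.1% reacted and 82.6% free.

    electrophile + nucleophile ⇌ acid set free + target (K = 3.60, k = 0.0774 /M/min)
    nucleophile + acid set free ⇌ protonated nucleophile, settled at all times (K = 2580 /M)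
    acid set free + free base ⇌ salt of the base, settled at all times (K = 500 /M)
    electrophile + target → side product (k = 0.458 /M/min)
    electrophile + acid set free ⇌ idle adduct, settled at all times (K = 14000 /M)

With the other charges and the time held, the reacted part moves 5 points at 14.5 mM or 30.9 mM of nucleophile, which takes it outside the forecast's range. The flask's own decay constant is 0.115 /h, beside my 0.110 /h. Scaled by nucleophile charge, my constant gives 0.276 /h for the neighbour flask with 50 mM of nucleophile. That flask shows 0.213 /h, with 1.4% of its electrophile left at 20 h.

All runs are calculated with constants of no real substance, noise included.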